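**Plan**
- Retrosynthetic cuts, in order: the six O–benzyl bonds; the aryl–CH= bond of the cinnamate (Heck); the coumarin C4–C4a bond (Friedel–Crafts, with methanol as leaving group at C4); the aryl ester bond C2(=O)–O1; then C3–C4 (formylation) and the ArO–CH2 ether bond.
- Enabling feature: in the benzo ring of the coumarin, C4a is para to the C7 oxygen and ortho to O1, so it is the most nucleophilic carbon of a 3,4-dioxygenated phenyl ester. C4 sits at the formyl oxidation level, so C2–C3–C4 can be carried as an aryl β-methoxyacrylate.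
- Forward order: a brominated aryloxyacetate is formylated, O-methylated and saponified; the acid is esterified with a dibenzyloxyphenol; acid then closes the pyranone ring, the only ring made. A Heck reaction joins the chain and a Lewis acid removes all benzyl groups.
- Stereochemistry: the single stereocenter is bought as (R)-danshensu and no bond to it is ever broken. The E alkene comes from the Heck reaction.

Key step: step 7

Remark: the β-methoxyacrylates are drawn Z (methoxy trans to the carbonyl), the usual outcome of formylation–methylation; the geometry is erased in the ring closure, so either isomer would serve.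
Remark: the formyl enolate has no fixed geometry and the methoxychromanone adduct is a diastereomer mixture, so both are written without configuration; (R)-danshensu is taken as the free acid.

**Route**

Step 1
Reactants: 1 2-(benzyloxy)phenol
Product: 2 2-(benzyloxy)-4-bromophenol
Conditions: NBS (1.0 equiv), MeCN, 0 °C
Reagents that add atoms: N-bromosuccinimide, O=C1CCC(=O)N1Br
Why: Electrophilic aromatic bromination of a phenol with NBS in a polar solvent goes para to the free hydroxyl, which outranks the benzyloxy group as a director, so bromine should enter C4.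

Step 2
Reactants: 2 2-(benzyloxy)-4-bromophenol
Product: 3 methyl 2-[2-(benzyloxy)-4-bromophenoxy]acetate
Conditions: BrCH2CO2Me, K2CO3, acetone, reflux
Reagents that add atoms: methyl bromoacetate, COC(=O)CBr
Why: Williamson etherification of a phenoxide with an α-halo ester is fast, and nothing else in the molecule reacts.

Step 3
Reactants: 3 methyl 2-[2-(benzyloxy)-4-bromophenoxy]acetate
Product: 5 methyl (Z)-2-[2-(benzyloxy)-4-bromophenoxy]-3-methoxyacrylate, via sodium formyl enolate 4 (not isolated)
Conditions: NaH, HCO2Me, DMF, 0 °C to rt; then Me2SO4, rt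
Reagents that add atoms: methyl formate, COC=O; dimethyl sulfate, COS(=O)(=O)OC
Why: Crossed Claisen formylation of the aryloxyacetate gives the stabilized formyl enolate, which the hard methylating agent alkylates on oxygen, as in the standard preparation of 2-substituted 3-methoxyacrylates.

Step 4
Reactants: 5 methyl (Z)-2-[2-(benzyloxy)-4-bromophenoxy]-3-methoxyacrylate
Product: 6 (Z)-2-[2-(benzyloxy)-4-bromophenoxy]-3-methoxyacrylic acid
Conditions: LiOH·H2O, THF/MeOH/H2O, rt; then 1 M HCl to pH 3, 0 °C
Reagents that add atoms: lithium hydroxide, [Li+].[OH-]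
Why: Saponification of the methyl ester at room temperature is routine for β-methoxyacrylates, and brief cold acidification should spare the enol ether.

Step 5
Reactants: 7 3,4-bis(benzyloxy)benzaldehyde
Product: 9 3,4-bis(benzyloxy)phenol, via aryl formate 8 (not isolated)
Conditions: mCPBA, CH2Cl2, rt; then K2CO3 (cat.), MeOH, rt
Reagents that add atoms: 3-chloroperoxybenzoic acid, OOC(=O)c1cccc(Cl)c1
Why: Baeyer–Villiger (Dakin-type) oxidation of an electron-rich benzaldehyde proceeds by aryl migration to the aryl formate, which methanolysis cleaves to the phenol.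

Step 6
Reactants: 6 (Z)-2-[2-(benzyloxy)-4-bromophenoxy]-3-methoxyacrylic acid; 9 3,4-bis(benzyloxy)phenol
Product: 10 3,4-bis(benzyloxy)phenyl (Z)-2-[2-(benzyloxy)-4-bromophenoxy]-3-methoxyacrylate
Conditions: DCC, DMAP (cat.), CH2Cl2, 0 °C to rt
Reagents that add atoms: none
Why: Steglich esterification through the acylpyridinium ion acylates phenols under neutral conditions that leave the enol ether intact.

Step 7
Reactants: 10 3,4-bis(benzyloxy)phenyl (Z)-2-[2-(benzyloxy)-4-bromophenoxy]-3-methoxyacrylate
Product: 12 6,7-bis(benzyloxy)-3-[2-(benzyloxy)-4-bromophenoxy]-2H-chromen-2-one, via 4-methoxychroman-2-one adduct 11 (not isolated)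
Conditions: TFA/CH2Cl2 (1:1), anhydrous, 0 °C to rt
Reagents that add atoms: none
Why: TFA protonates the push–pull enol ether (at the α carbon, or at the carbonyl oxygen to give the vinylogous equivalent) and so generates a methoxycarbenium ion at the future C4; the ester arene attacks it to form C4–C4a, rearomatization gives adduct 11, and acid-promoted loss of methanol through the para-alkoxybenzylic cation installs C3=C4. This is the ring-forming half of a Pechmann condensation run on a preformed aryl ester, the known acid cyclization of aryl β-alkoxyacrylates and formylacetate equivalents to 4-unsubstituted coumarins. The pyranone ring closes by a six-membered 6-exo-trig Friedel–Crafts attack of the arene carbon on the exocyclic C=O+ bond, and the enol ether geometry is lost on protonation. No stereocenter remains, since the two transient ones of 11 vanish on elimination. Two selectivities are needed: on the ester ring, attack at the unhindered carbon para to a benzyloxy group and ortho to the ester oxygen, not at the carbon flanked by two oxygens, secures the 6,7-pattern; and the ester ring must win over the brominated aryloxy ring, whose only free ortho carbon lacks a para donor, is deactivated by bromine and would have to close a five-membered benzofuran ring. Dilute TFA at or below room temperature is chosen because aryl benzyl ethers tolerate it.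

Step 8
Reactants: 13 (R)-3-(3,4-dihydroxyphenyl)-2-hydroxypropanoic acid ((R)-danshensu)
Product: 14 benzyl (R)-3-[3,4-bis(benzyloxy)phenyl]-2-hydroxypropanoate
Conditions: BnBr (3.3 equiv), K2CO3, DMF, rt, argon
Reagents that add atoms: benzyl bromide, BrCc1ccccc1
Why: Carbonate deprotonates only the carboxylic acid and the two phenols, so SN2 benzylation should give the benzyl ester bis(benzyl ether) and leave the secondary alcohol and the stereocenter untouched.

Step 9
Reactants: 14 benzyl (R)-3-[3,4-bis(benzyloxy)phenyl]-2-hydroxypropanoate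
Product: 15 benzyl (R)-2-(acryloyloxy)-3-[3,4-bis(benzyloxy)phenyl]propanoate
Conditions: CH2=CHCOCl, Et3N, CH2Cl2, −20 to 0 °C
Reagents that add atoms: acryloyl chloride, C=CC(=O)Cl
Why: O-Acylation of the secondary alcohol with an acid chloride and a tertiary amine breaks no bond at the stereocenter, which therefore stays R.

Step 10
Reactants: 12 6,7-bis(benzyloxy)-3-[2-(benzyloxy)-4-bromophenoxy]-2H-chromen-2-one; 15 benzyl (R)-2-(acryloyloxy)-3-[3,4-bis(benzyloxy)phenyl]propanoate
Product: 16 benzyl (R)-2-{[(E)-3-{3-(benzyloxy)-4-{[6,7-bis(benzyloxy)-2-oxo-2H-chromen-3-yl]oxy}phenyl}acryloyl]oxy}-3-[3,4-bis(benzyloxy)phenyl]propanoate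
Conditions: Pd[P(t-Bu)3]2 (5 mol %), Cy2NMe, 1,4-dioxane, 50 °C
Reagents that add atoms: none
Why: In this Heck reaction, oxidative addition of the aryl bromide to the electron-rich zerovalent palladium complex, syn insertion of the acrylate and syn β-hydride elimination give the E-cinnamate, and the hindered amine base at 50 °C should not epimerize the α-acyloxy ester.

Step 11
Reactants: 16 the hexabenzyl compound from step 10
Product: 17 (R)-3-(3,4-dihydroxyphenyl)-2-{[(E)-3-{4-[(6,7-dihydroxy-2-oxo-2H-chromen-3-yl)oxy]-3-hydroxyphenyl}acryloyl]oxy}propanoic acid (CNP0318082.1)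
Conditions: BCl3 (excess), C6HMe5 (pentamethylbenzene), CH2Cl2, −78 to −20 °C; then H2O, argon
Reagents that add atoms: none
Why: BCl3 ionizes the aryl benzyl ethers and the benzyl ester at low temperature while pentamethylbenzene traps the benzyl cations, a non-reductive debenzylation that should spare both alkenes, the lactone and the cinnamate ester.

**Compound list**

1 | 2-(benzyloxy)phenol | Oc1ccccc1OCc1ccccc1 | starting material
2 | 2-(benzyloxy)-4-bromophenol | Oc1ccc(Br)cc1OCc1ccccc1 | intermediate
3 | methyl 2-[2-(benzyloxy)-4-bromophenoxy]acetate | COC(=O)COc1ccc(Br)cc1OCc1ccccc1 | intermediate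
4 | sodium enolate of methyl 2-[2-(benzyloxy)-4-bromophenoxy]-3-oxopropanoate (formyl enolate, not isolated) | [Na+].[O-]C=C(Oc1ccc(Br)cc1OCc1ccccc1)C(=O)OC | intermediate
5 | methyl (Z)-2-[2-(benzyloxy)-4-bromophenoxy]-3-methoxyacrylate | CO/C=C(\Oc1ccc(Br)cc1OCc1ccccc1)C(=O)OC | intermediate
6 | (Z)-2-[2-(benzyloxy)-4-bromophenoxy]-3-methoxyacrylic acid | CO/C=C(\Oc1ccc(Br)cc1OCc1ccccc1)C(=O)O | intermediate
7 | 3,4-bis(benzyloxy)benzaldehyde | O=Cc1ccc(OCc2ccccc2)c(OCc2ccccc2)c1 | starting material
8 | 3,4-bis(benzyloxy)phenyl formate (not isolated) | O=COc1ccc(OCc2ccccc2)c(OCc2ccccc2)c1 | intermediate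
9 | 3,4-bis(benzyloxy)phenol | Oc1ccc(OCc2ccccc2)c(OCc2ccccc2)c1 | intermediate
10 | 3,4-bis(benzyloxy)phenyl (Z)-2-[2-(benzyloxy)-4-bromophenoxy]-3-methoxyacrylate | CO/C=C(\Oc1ccc(Br)cc1OCc1ccccc1)C(=O)Oc1ccc(OCc2ccccc2)c(OCc2ccccc2)c1 | intermediate
11 | 6,7-bis(benzyloxy)-3-[2-(benzyloxy)-4-bromophenoxy]-4-methoxychroman-2-one (diastereomer mixture, not isolated) | COC1c2cc(OCc3ccccc3)c(OCc3ccccc3)cc2OC(=O)C1Oc1ccc(Br)cc1OCc1ccccc1 | intermediate
12 | 6,7-bis(benzyloxy)-3-[2-(benzyloxy)-4-bromophenoxy]-2H-chromen-2-one | O=c1oc2cc(OCc3ccccc3)c(OCc3ccccc3)cc2cc1Oc1ccc(Br)cc1OCc1ccccc1 | intermediate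
13 | (R)-3-(3,4-dihydroxyphenyl)-2-hydroxypropanoic acid ((R)-danshensu) | O[C@H](Cc1ccc(O)c(O)c1)C(=O)O | starting material
14 | benzyl (R)-3-[3,4-bis(benzyloxy)phenyl]-2-hydroxypropanoate | O[C@H](Cc1ccc(OCc2ccccc2)c(OCc2ccccc2)c1)C(=O)OCc1ccccc1 | intermediate
15 | benzyl (R)-2-(acryloyloxy)-3-[3,4-bis(benzyloxy)phenyl]propanoate | C=CC(=O)O[C@H](Cc1ccc(OCc2ccccc2)c(OCc2ccccc2)c1)C(=O)OCc1ccccc1 | intermediate
16 | benzyl (R)-2-{[(E)-3-{3-(benzyloxy)-4-{[6,7-bis(benzyloxy)-2-oxo-2H-chromen-3-yl]oxy}phenyl}acryloyl]oxy}-3-[3,4-bis(benzyloxy)phenyl]propanoate | O=C(/C=C/c1ccc(Oc2cc3cc(OCc4ccccc4)c(OCc4ccccc4)cc3oc2=O)c(OCc2ccccc2)c1)O[C@H](Cc1ccc(OCc2ccccc2)c(OCc2ccccc2)c1)C(=O)OCc1ccccc1 | intermediate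
17 | (R)-3-(3,4-dihydroxyphenyl)-2-{[(E)-3-{4-[(6,7-dihydroxy-2-oxo-2H-chromen-3-yl)oxy]-3-hydroxyphenyl}acryloyl]oxy}propanoic acid (CNP0318082.1) | O=C(/C=C/c1ccc(Oc2cc3cc(O)c(O)cc3oc2=O)c(O)c1)O[C@H](Cc1ccc(O)c(O)c1)C(=O)O | target

**Step count**

Total: 11 steps. Longest linear sequence: 8 steps (steps 1, 2, 3, 4, 6, 7, 10, 11).

**Steps most likely to fail**

Step 7. The acidity needed to ionize the push–pull enol ether may exceed what the aryl benzyl ethers tolerate, leading to debenzylation and benzyl migration. Closure by the brominated aryloxy ring to a benzofuran may also compete. The fallback builds the pyranone by a Perkin-type condensation, which forms C3–C4 by aldol dehydration after O-acylation. It sets out from 3 and 9. Saponification of 3 (LiOH, THF/H2O) should give [2-(benzyloxy)-4-bromophenoxy]acetic acid F1. Magnesium-mediated ortho-formylation of 9 (MgCl2, Et3N, paraformaldehyde, MeCN, reflux) should give 4,5-bis(benzyloxy)-2-hydroxybenzaldehyde F2. Heating F1 with F2 and DCC in DMSO at 110 °C should give coumarin 12, where the route is rejoined.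

Step 11. Cleavage of the six benzyl groups may be uneven: the benzyl ester ionizes more slowly than the aryl ethers, and the warming needed to finish it invites C-benzylation of the freed catechol rings and attack on the α-acyloxy ester. The fallback carries the danshensu half with 4-methoxybenzyl groups, which ionize at −78 °C, so that no benzyl ester has to be cleaved. It sets out from 13 and 12. Alkylation of 13 with 4-methoxybenzyl chloride (K2CO3, Bu4NI, DMF) should give 4-methoxybenzyl (R)-3-{3,4-bis[(4-methoxybenzyl)oxy]phenyl}-2-hydroxypropanoate F3. Acryloylation as in step 9 should give 4-methoxybenzyl (R)-2-(acryloyloxy)-3-{3,4-bis[(4-methoxybenzyl)oxy]phenyl}propanoate F4. Heck coupling of F4 with 12 as in step 10 should give 4-methoxybenzyl (R)-2-{[(E)-3-{3-(benzyloxy)-4-{[6,7-bis(benzyloxy)-2-oxo-2H-chromen-3-yl]oxy}phenyl}acryloyl]oxy}-3-{3,4-bis[(4-methoxybenzyl)oxy]phenyl}propanoate F5. BCl3 with pentamethylbenzene in CH2Cl2 at −78 °C should then release 17 directly.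

Step 10. Oxidative addition into the electron-rich aryl bromide may be sluggish, leaving time for oligomerization of the valuable acrylate or base-induced epimerization at its α-acyloxy ester center. The fallback makes the alkene with a cheap, robust acrylate and attaches the chiral alcohol afterwards. It sets out from 12. Heck reaction with acrylic acid under forcing conditions (Pd(OAc)2, P(o-tol)3, Et3N, DMF, 100 °C) should give (E)-3-{3-(benzyloxy)-4-{[6,7-bis(benzyloxy)-2-oxo-2H-chromen-3-yl]oxy}phenyl}acrylic acid F6. Steglich esterification of F6 with alcohol 14 (DCC, DMAP, CH2Cl2) should give 16, where the route is rejoined.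

**Further compounds**

F1 | step 7 | [2-(benzyloxy)-4-bromophenoxy]acetic acid | OC(=O)COc1ccc(Br)cc1OCc1ccccc1
F2 | step 7 | 4,5-bis(benzyloxy)-2-hydroxybenzaldehyde | O=Cc1cc(OCc2ccccc2)c(OCc2ccccc2)cc1O
F3 | step 11 | 4-methoxybenzyl (R)-3-{3,4-bis[(4-methoxybenzyl)oxy]phenyl}-2-hydroxypropanoate | O[C@H](Cc1ccc(OCc2ccc(OC)cc2)c(OCc2ccc(OC)cc2)c1)C(=O)OCc1ccc(OC)cc1
F4 | step 11 | 4-methoxybenzyl (R)-2-(acryloyloxy)-3-{3,4-bis[(4-methoxybenzyl)oxy]phenyl}propanoate | C=CC(=O)O[C@H](Cc1ccc(OCc2ccc(OC)cc2)c(OCc2ccc(OC)cc2)c1)C(=O)OCc1ccc(OC)cc1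
F5 | step 11 | 4-methoxybenzyl (R)-2-{[(E)-3-{3-(benzyloxy)-4-{[6,7-bis(benzyloxy)-2-oxo-2H-chromen-3-yl]oxy}phenyl}acryloyl]oxy}-3-{3,4-bis[(4-methoxybenzyl)oxy]phenyl}propanoate | O=C(/C=C/c1ccc(Oc2cc3cc(OCc4ccccc4)c(OCc4ccccc4)cc3oc2=O)c(OCc2ccccc2)c1)O[C@H](Cc1ccc(OCc2ccc(OC)cc2)c(OCc2ccc(OC)cc2)c1)C(=O)OCc1ccc(OC)cc1
F6 | step 10 | (E)-3-{3-(benzyloxy)-4-{[6,7-bis(benzyloxy)-2-oxo-2H-chromen-3-yl]oxy}phenyl}acrylic acid | OC(=O)/C=C/c1ccc(Oc2cc3cc(OCc4ccccc4)c(OCc4ccccc4)cc3oc2=O)c(OCc2ccccc2)c1
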